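**Retrosynthetic overview**

1. Target 25 ← O-acetylation, ester demethylation and reductive removal of the auxiliary ← imide 21 ← C12–C13 bond: decarboxylative radical conjugate addition of the decalin redox-active ester 16 to the (R)-oxazolidinone crotonyl imide 20.
2. Enabling feature: C12 is a primary carbon outside ring B, two bonds from C9, whose radical can reach C8=C17 only by 4-exo or 5-endo closure and therefore survives to couple, so it can carry a sacrificial carboxyl carbon. C13 lies beta to the oxygen-bearing C15, so C13, its methyl, C14 and C15 map onto a crotonyl unit with C15 at the acyl level.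
3. 16 ← deoxygenation at C3 and enzymatic resolution ← racemic decalin 10 ← Mn(OAc)3/Cu(OAc)2 oxidative radical bicyclization of acyclic keto diester 9: ring A closes first (C4–C5), then ring B (C9–C10), and termination installs the exocyclic C8=C17 alkene.
4. 9 ← dianion of methyl 2-methyl-3-oxobutanoate + allylic bromide 6 ← geranyl bromide + tert-butyl acetate.

Key step: step 12

Remark: labdane numbering is used for atoms (C4 carries the carboxyl carbon C19, C10 the angular methyl, C8=C17 is the exocyclic alkene, C9 carries C11–C12, C13 is the methyl-bearing side-chain carbon); the carbinol configuration of 11 depends on the enzyme chosen and is drawn equatorial, which has no consequence because that carbon becomes CH2 in step 8.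

**Route**

Step 1
Reactants: 1 tert-butyl acetate; 2 geranyl bromide, (2E)-1-bromo-3,7-dimethylocta-2,6-diene
Product: 4 tert-butyl (4E)-5,9-dimethyldeca-4,8-dienoate, via lithium enolate of tert-butyl acetate 3 (not isolated)
Conditions: LiN(i-Pr)2, THF, −78 °C; then 2, DMPU, −78 → −20 °C
Reagents that add atoms: none
Why: Alkylation of a lithium ester enolate (SN2) at the primary allylic bromide; no stereocenter is formed and the (E)-alkene is retained.

Step 2
Reactants: 4 tert-butyl (4E)-5,9-dimethyldeca-4,8-dienoate
Product: 5 tert-butyl (4E,8E)-10-hydroxy-5,9-dimethyldeca-4,8-dienoate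
Conditions: SeO2 (cat.), t-BuOOH, salicylic acid (cat.), CH2Cl2, rt
Reagents that add atoms: selenium dioxide O=[Se]=O (oxygen relay); tert-butyl hydroperoxide CC(C)(C)OO (terminal oxygen source)
Why: Selenium dioxide allylic oxidation (ene reaction followed by [2,3]-sigmatropic shift) should take place at the (E)-methyl group of the terminal trisubstituted alkene and give the (E)-allylic alcohol.

Step 3
Reactants: 5 tert-butyl (4E,8E)-10-hydroxy-5,9-dimethyldeca-4,8-dienoate
Product: 6 tert-butyl (4E,8E)-10-bromo-5,9-dimethyldeca-4,8-dienoate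
Conditions: CBr4, PPh3, CH2Cl2, 0 °C
Reagents that add atoms: tetrabromomethane BrC(Br)(Br)Br
Why: Appel reaction of the primary allylic alcohol under neutral conditions, without allylic transposition and without loss of the tert-butyl ester.

Step 4
Reactants: 7 methyl 2-methyl-3-oxobutanoate; 6 tert-butyl (4E,8E)-10-bromo-5,9-dimethyldeca-4,8-dienoate
Product: 9 1-tert-butyl 14-methyl (4E,8E)-5,9,13-trimethyl-12-oxotetradeca-4,8-dienedioate, via acetoacetate dianion 8 (not isolated)
Conditions: NaH then n-BuLi, THF, 0 °C; then 6, 0 °C; aq. NH4Cl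
Reagents that add atoms: none
Why: Acetoacetate dianion alkylation, in which the more basic terminal carbanion displaces the allylic bromide by SN2; the stereocenter between the two carbonyl groups forms as a racemate and is erased in step 5.

Step 5
Reactants: 9 1-tert-butyl 14-methyl (4E,8E)-5,9,13-trimethyl-12-oxotetradeca-4,8-dienedioate
Product: 10 racemic methyl (1S,4aS,5R,8aS)-5-[3-(tert-butoxy)-3-oxopropyl]-1,4a-dimethyl-6-methylidene-2-oxodecahydronaphthalene-1-carboxylate
Conditions: Mn(OAc)3·2H2O (2.2 equiv), Cu(OAc)2·H2O (1 equiv, reoxidised in situ by Mn(OAc)3), degassed AcOH, rt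
Reagents that add atoms: none
Why: Oxidative free-radical polyene cyclization: Mn(OAc)3 generates the alpha-keto ester radical at C4, two 6-endo closures through chair-chair transition states of the (E,E)-diene should give the trans-decalin with the ester axial (cis to the angular methyl) and the C9 side chain equatorial, and Cu(OAc)2 converts the tertiary C8 radical by oxidative elimination into the less substituted exocyclic alkene; the product is racemic.

Step 6
Reactants: 10 racemic methyl (1S,4aS,5R,8aS)-5-[3-(tert-butoxy)-3-oxopropyl]-1,4a-dimethyl-6-methylidene-2-oxodecahydronaphthalene-1-carboxylate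
Product: 11 methyl (1S,2R,4aS,5R,8aS)-5-[3-(tert-butoxy)-3-oxopropyl]-2-hydroxy-1,4a-dimethyl-6-methylidenedecahydronaphthalene-1-carboxylate
Conditions: ketoreductase (NADPH-dependent, chosen from a commercial panel for reduction of the (1S,4aS,5R,8aS) ketone only), NADP+ (cat.), i-PrOH (10 vol%), potassium phosphate buffer pH 7, DMSO (10 vol%), 30 °C, stopped at half conversion
Reagents that add atoms: none
Why: Enzymatic kinetic resolution by enantiomer-selective ketone reduction, a reaction type known for cyclic alpha,alpha-disubstituted beta-keto esters: only one enantiomer should be reduced, the mirror-image ketone is left and removed by chromatography, and the carbinol stereocenter is set by the enzyme's hydride delivery and removed again in step 8.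

Step 7
Reactants: 11 methyl (1S,2R,4aS,5R,8aS)-5-[3-(tert-butoxy)-3-oxopropyl]-2-hydroxy-1,4a-dimethyl-6-methylidenedecahydronaphthalene-1-carboxylate
Product: 12 methyl (1S,2R,4aS,5R,8aS)-5-[3-(tert-butoxy)-3-oxopropyl]-2-[(1H-imidazol-1-ylcarbonothioyl)oxy]-1,4a-dimethyl-6-methylidenedecahydronaphthalene-1-carboxylate
Conditions: 1,1'-thiocarbonyldiimidazole, DMAP (cat.), ClCH2CH2Cl, 80 °C
Reagents that add atoms: 1,1'-thiocarbonyldiimidazole S=C(n1ccnc1)n1ccnc1
Why: Thiocarbonylation of the hindered secondary alcohol under neutral conditions (first half of a Barton–McCombie deoxygenation) avoids an alkoxide and thus retro-aldol opening of the beta-hydroxy ester.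

Step 8
Reactants: 12 methyl (1S,2R,4aS,5R,8aS)-5-[3-(tert-butoxy)-3-oxopropyl]-2-[(1H-imidazol-1-ylcarbonothioyl)oxy]-1,4a-dimethyl-6-methylidenedecahydronaphthalene-1-carboxylate
Product: 13 methyl (1R,4aS,5R,8aS)-5-[3-(tert-butoxy)-3-oxopropyl]-1,4a-dimethyl-6-methylidenedecahydronaphthalene-1-carboxylate
Conditions: Bu3SnH, AIBN (cat.), toluene, 110 °C
Reagents that add atoms: none
Why: Barton–McCombie deoxygenation, in which the stannyl radical adds to C=S, the secondary ring radical fragments out and is reduced by Bu3SnH; the unactivated exocyclic alkene and both esters should be inert, and the carbinol stereocenter disappears.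

Step 9
Reactants: 13 methyl (1R,4aS,5R,8aS)-5-[3-(tert-butoxy)-3-oxopropyl]-1,4a-dimethyl-6-methylidenedecahydronaphthalene-1-carboxylate
Product: 15 methyl (1R,4aS,5R,8aS)-5-(2-carboxyethyl)-1,4a-dimethyl-6-methylidenedecahydronaphthalene-1-carboxylate, via trimethylsilyl ester 14 (not isolated)
Conditions: Me3SiOTf, 2,6-lutidine, CH2Cl2, 0 °C; then H2O
Reagents that add atoms: none
Why: Silyl triflate-mediated cleavage of the tert-butyl ester (loss of isobutene from the O-silylated ester, buffered by 2,6-lutidine) should leave the hindered methyl ester and the acid-sensitive exocyclic alkene intact; the silyl ester is hydrolysed on work-up.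

Step 10
Reactants: 15 methyl (1R,4aS,5R,8aS)-5-(2-carboxyethyl)-1,4a-dimethyl-6-methylidenedecahydronaphthalene-1-carboxylate
Product: 16 methyl (1R,4aS,5R,8aS)-5-{3-[(1,3-dioxoisoindolin-2-yl)oxy]-3-oxopropyl}-1,4a-dimethyl-6-methylidenedecahydronaphthalene-1-carboxylate
Conditions: N-hydroxyphthalimide, N,N'-diisopropylcarbodiimide, DMAP (cat.), CH2Cl2, rt
Reagents that add atoms: N-hydroxyphthalimide O=C1c2ccccc2C(=O)N1O
Why: Carbodiimide-mediated (Steglich-type) esterification of the unhindered acid gives the redox-active N-acyloxyphthalimide.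

Step 11
Reactants: 17 (4R)-4-(diphenylmethyl)-1,3-oxazolidin-2-one; 18 (2E)-but-2-enoyl chloride
Product: 20 (4R)-3-[(2E)-but-2-enoyl]-4-(diphenylmethyl)-1,3-oxazolidin-2-one, via N-lithio oxazolidinone 19 (not isolated)
Conditions: n-BuLi, THF, −78 °C; then 18, −78 → 0 °C
Reagents that add atoms: none
Why: N-Acylation of the lithiated oxazolidinone with the acid chloride; the auxiliary stereocenter and the (E)-alkene are not affected.

Step 12
Reactants: 16 methyl (1R,4aS,5R,8aS)-5-{3-[(1,3-dioxoisoindolin-2-yl)oxy]-3-oxopropyl}-1,4a-dimethyl-6-methylidenedecahydronaphthalene-1-carboxylate; 20 (4R)-3-[(2E)-but-2-enoyl]-4-(diphenylmethyl)-1,3-oxazolidin-2-one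
Product: 21 methyl (1R,4aS,5R,8aS)-5-{(3R)-5-[(4R)-4-(diphenylmethyl)-2-oxo-1,3-oxazolidin-3-yl]-3-methyl-5-oxopentyl}-1,4a-dimethyl-6-methylidenedecahydronaphthalene-1-carboxylate
Conditions: 20 (2 equiv), Yb(OTf)3 (2 equiv), Hantzsch ester (1.5 equiv), fac-Ir(ppy)3 (1 mol %), CH2Cl2/THF 4:1, blue LEDs, −40 °C
Reagents that add atoms: none
Why: Single-electron reduction of the N-acyloxyphthalimide by photoexcited fac-Ir(ppy)3 (turned over by the Hantzsch ester) releases CO2 and phthalimide anion and leaves the primary C12 radical, which adds as a nucleophilic radical to C13, the beta-carbon of the Yb(OTf)3-chelated imide, and the resulting alpha-acyl radical takes a hydrogen atom from the Hantzsch ester. The closest known reaction types are the Lewis-acid-templated, auxiliary-controlled radical conjugate addition to N-enoyl oxazolidinones and the reductive decarboxylative Giese addition of N-acyloxyphthalimides. No ring is closed. The new stereocenter C13 is set by the auxiliary: bidentate chelation holds the imide in the syn, s-cis form, the diphenylmethyl group of the (R)-oxazolidinone covers the Re face of C13, and attack on the Si face gives 13R. The step needs addition to outrun hydrogen abstraction from the Hantzsch ester, which Lewis-acid activation and excess acceptor should secure, and it needs the radical to ignore the C8=C17 alkene, which is expected because closure would be 4-exo or 5-endo and the alkene is electron-rich.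

Step 13
Reactants: 21 methyl (1R,4aS,5R,8aS)-5-{(3R)-5-[(4R)-4-(diphenylmethyl)-2-oxo-1,3-oxazolidin-3-yl]-3-methyl-5-oxopentyl}-1,4a-dimethyl-6-methylidenedecahydronaphthalene-1-carboxylate
Product: 22 methyl (1R,4aS,5R,8aS)-5-[(3R)-5-hydroxy-3-methylpentyl]-1,4a-dimethyl-6-methylidenedecahydronaphthalene-1-carboxylate
Conditions: LiBH4, THF, MeOH (1 equiv), 0 °C
Reagents that add atoms: none
Why: Reductive cleavage of the N-acyl oxazolidinone gives the primary alcohol and returns the auxiliary; the axial, neopentyl-type methyl ester at C4 is too hindered to be reduced at this temperature and C13 cannot epimerise.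

Step 14
Reactants: 22 methyl (1R,4aS,5R,8aS)-5-[(3R)-5-hydroxy-3-methylpentyl]-1,4a-dimethyl-6-methylidenedecahydronaphthalene-1-carboxylate
Product: 24 (1R,4aS,5R,8aS)-5-[(3R)-5-hydroxy-3-methylpentyl]-1,4a-dimethyl-6-methylidenedecahydronaphthalene-1-carboxylic acid, via sodium carboxylate 23 (not isolated)
Conditions: NaSEt, DMF, 120 °C; then aq. HCl
Reagents that add atoms: none
Why: SN2 demethylation of the hindered methyl ester by ethanethiolate (attack at the methyl carbon instead of the shielded carbonyl), the usual way to free axial C4 acids of diterpenoids; alkene and stereocenters are untouched.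

Step 15
Reactants: 24 (1R,4aS,5R,8aS)-5-[(3R)-5-hydroxy-3-methylpentyl]-1,4a-dimethyl-6-methylidenedecahydronaphthalene-1-carboxylic acid
Product: 25 (1R,4aS,5R,8aS)-5-[(3R)-5-acetoxy-3-methylpentyl]-1,4a-dimethyl-6-methylidenedecahydronaphthalene-1-carboxylic acid (target)
Conditions: Ac2O (1.1 equiv), pyridine, CH2Cl2, 0 °C → rt; aqueous work-up
Reagents that add atoms: acetic anhydride CC(=O)OC(C)=O
Why: Selective O-acetylation of the primary alcohol by nucleophilic catalysis with pyridine; the hindered tertiary carboxylic acid should not compete at this temperature with a slight excess of anhydride.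

**Compound list**

1 | tert-butyl acetate | CC(=O)OC(C)(C)C | starting material
2 | geranyl bromide, (2E)-1-bromo-3,7-dimethylocta-2,6-diene | CC(C)=CCC/C(C)=C/CBr | starting material
3 | lithium enolate of tert-butyl acetate | [Li+].[O-]C(=C)OC(C)(C)C | intermediate (not isolated)
4 | tert-butyl (4E)-5,9-dimethyldeca-4,8-dienoate | CC(C)=CCC/C(C)=C/CCC(=O)OC(C)(C)C | intermediate
5 | tert-butyl (4E,8E)-10-hydroxy-5,9-dimethyldeca-4,8-dienoate | OC/C(C)=C/CC/C(C)=C/CCC(=O)OC(C)(C)C | intermediate
6 | tert-butyl (4E,8E)-10-bromo-5,9-dimethyldeca-4,8-dienoate | BrC/C(C)=C/CC/C(C)=C/CCC(=O)OC(C)(C)C | intermediate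
7 | methyl 2-methyl-3-oxobutanoate | COC(=O)C(C)C(C)=O | starting material
8 | sodium lithium dienolate (dianion) of methyl 2-methyl-3-oxobutanoate | [Na+].[Li+].[O-]C(=C)C(C)=C([O-])OC | intermediate (not isolated)
9 | 1-tert-butyl 14-methyl (4E,8E)-5,9,13-trimethyl-12-oxotetradeca-4,8-dienedioate (racemic at C13) | COC(=O)C(C)C(=O)CC/C(C)=C/CC/C(C)=C/CCC(=O)OC(C)(C)C | intermediate
10 | racemic methyl (1S,4aS,5R,8aS)-5-[3-(tert-butoxy)-3-oxopropyl]-1,4a-dimethyl-6-methylidene-2-oxodecahydronaphthalene-1-carboxylate (the enantiomer carried on is drawn) | C=C1CC[C@H]2[C@@](C)(CCC(=O)[C@@]2(C)C(=O)OC)[C@@H]1CCC(=O)OC(C)(C)C | intermediate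
11 | methyl (1S,2R,4aS,5R,8aS)-5-[3-(tert-butoxy)-3-oxopropyl]-2-hydroxy-1,4a-dimethyl-6-methylidenedecahydronaphthalene-1-carboxylate | C=C1CC[C@H]2[C@@](C)(CC[C@@H](O)[C@@]2(C)C(=O)OC)[C@@H]1CCC(=O)OC(C)(C)C | intermediate
12 | methyl (1S,2R,4aS,5R,8aS)-5-[3-(tert-butoxy)-3-oxopropyl]-2-[(1H-imidazol-1-ylcarbonothioyl)oxy]-1,4a-dimethyl-6-methylidenedecahydronaphthalene-1-carboxylate | C=C1CC[C@H]2[C@@](C)(CC[C@@H](OC(=S)n3ccnc3)[C@@]2(C)C(=O)OC)[C@@H]1CCC(=O)OC(C)(C)C | intermediate
13 | methyl (1R,4aS,5R,8aS)-5-[3-(tert-butoxy)-3-oxopropyl]-1,4a-dimethyl-6-methylidenedecahydronaphthalene-1-carboxylate | C=C1CC[C@H]2[C@@](C)(CCC[C@@]2(C)C(=O)OC)[C@@H]1CCC(=O)OC(C)(C)C | intermediate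
14 | methyl (1R,4aS,5R,8aS)-1,4a-dimethyl-6-methylidene-5-{3-oxo-3-[(trimethylsilyl)oxy]propyl}decahydronaphthalene-1-carboxylate | C=C1CC[C@H]2[C@@](C)(CCC[C@@]2(C)C(=O)OC)[C@@H]1CCC(=O)O[Si](C)(C)C | intermediate (not isolated)
15 | methyl (1R,4aS,5R,8aS)-5-(2-carboxyethyl)-1,4a-dimethyl-6-methylidenedecahydronaphthalene-1-carboxylate | C=C1CC[C@H]2[C@@](C)(CCC[C@@]2(C)C(=O)OC)[C@@H]1CCC(=O)O | intermediate
16 | methyl (1R,4aS,5R,8aS)-5-{3-[(1,3-dioxoisoindolin-2-yl)oxy]-3-oxopropyl}-1,4a-dimethyl-6-methylidenedecahydronaphthalene-1-carboxylate | C=C1CC[C@H]2[C@@](C)(CCC[C@@]2(C)C(=O)OC)[C@@H]1CCC(=O)ON1C(=O)c2ccccc2C1=O | intermediate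
17 | (4R)-4-(diphenylmethyl)-1,3-oxazolidin-2-one | O=C1OC[C@H](N1)C(c1ccccc1)c1ccccc1 | starting material
18 | (2E)-but-2-enoyl chloride | C/C=C/C(=O)Cl | starting material
19 | N-lithio salt of (4R)-4-(diphenylmethyl)-1,3-oxazolidin-2-one | [Li+].O=C1OC[C@H]([N-]1)C(c1ccccc1)c1ccccc1 | intermediate (not isolated)
20 | (4R)-3-[(2E)-but-2-enoyl]-4-(diphenylmethyl)-1,3-oxazolidin-2-one | C/C=C/C(=O)N1C(=O)OC[C@H]1C(c1ccccc1)c1ccccc1 | intermediate
21 | methyl (1R,4aS,5R,8aS)-5-{(3R)-5-[(4R)-4-(diphenylmethyl)-2-oxo-1,3-oxazolidin-3-yl]-3-methyl-5-oxopentyl}-1,4a-dimethyl-6-methylidenedecahydronaphthalene-1-carboxylate | C=C1CC[C@H]2[C@@](C)(CCC[C@@]2(C)C(=O)OC)[C@@H]1CC[C@@H](C)CC(=O)N1C(=O)OC[C@H]1C(c1ccccc1)c1ccccc1 | intermediate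
22 | methyl (1R,4aS,5R,8aS)-5-[(3R)-5-hydroxy-3-methylpentyl]-1,4a-dimethyl-6-methylidenedecahydronaphthalene-1-carboxylate | C=C1CC[C@H]2[C@@](C)(CCC[C@@]2(C)C(=O)OC)[C@@H]1CC[C@@H](C)CCO | intermediate
23 | sodium (1R,4aS,5R,8aS)-5-[(3R)-5-hydroxy-3-methylpentyl]-1,4a-dimethyl-6-methylidenedecahydronaphthalene-1-carboxylate | [Na+].C=C1CC[C@H]2[C@@](C)(CCC[C@@]2(C)C(=O)[O-])[C@@H]1CC[C@@H](C)CCO | intermediate (not isolated)
24 | (1R,4aS,5R,8aS)-5-[(3R)-5-hydroxy-3-methylpentyl]-1,4a-dimethyl-6-methylidenedecahydronaphthalene-1-carboxylic acid | C=C1CC[C@H]2[C@@](C)(CCC[C@@]2(C)C(=O)O)[C@@H]1CC[C@@H](C)CCO | intermediate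
25 | (1R,4aS,5R,8aS)-5-[(3R)-5-acetoxy-3-methylpentyl]-1,4a-dimethyl-6-methylidenedecahydronaphthalene-1-carboxylic acid | C=C1CC[C@H]2[C@@](C)(CCC[C@@]2(C)C(=O)O)[C@@H]1CC[C@@H](C)CCOC(C)=O | target

**Step count and risks**

Total step count: 15. Longest linear sequence: 14 steps (steps 1–10 and 12–15); step 11 is a one-step branch.

Steps most likely to fail:

Step 12. The primary radical may be reduced by the Hantzsch ester faster than it adds to the beta-methyl-substituted acceptor, or part of the addition may run through imide that is not chelated, which would erode facial selectivity. The fallback is polar and sets out from 16: visible-light iododecarboxylation (LiI, PPh3 cat., blue light) should give the primary iodide methyl (1R,4aS,5R,8aS)-5-(2-iodoethyl)-1,4a-dimethyl-6-methylidenedecahydronaphthalene-1-carboxylate F1. Magnesium insertion in Et2O would give the alkylmagnesium iodide F2, which is added in the presence of CuBr·SMe2 in THF at −78 °C to imide 20 (auxiliary-controlled organocopper conjugate addition through the magnesium chelate, attack anti to the diphenylmethyl group). This comes back to the route at 21.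

Step 5. The tertiary C8 radical may be oxidised to the cation instead of undergoing oxidative elimination, so that endocyclic alkene isomers form or the side-chain tert-butyl ester captures the cation as a delta-lactone, and over-oxidation may lower the mass balance. The fallback sets out from 9: selenenylation (NaH, PhSeCl, THF, 0 °C) gives the alpha-phenylselanyl keto diester F3. Photochemical phenylselenium group-transfer bicyclization (hν, benzene) gives the tertiary selenide F4, and oxidation with H2O2/pyridine followed by selenoxide syn-elimination toward the methyl group comes back to the route at racemic 10.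

Step 6. The enzyme may discriminate too little between the two enantiomers, or turnover of the hindered, lipophilic ketone may be slow. The fallback sets out from 10: preparative chromatography on a chiral stationary phase (supercritical CO2/MeOH) gives the single-enantiomer ketone F5, and NaBH4 in MeOH at 0 °C (axial hydride delivery, equatorial alcohol) comes back to the route at 11.

Further compounds
F1 | step 12 | methyl (1R,4aS,5R,8aS)-5-(2-iodoethyl)-1,4a-dimethyl-6-methylidenedecahydronaphthalene-1-carboxylate | C=C1CC[C@H]2[C@@](C)(CCC[C@@]2(C)C(=O)OC)[C@@H]1CCI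
F2 | step 12 | alkylmagnesium iodide from F1 (iodine replaced by MgI) | C=C1CC[C@H]2[C@@](C)(CCC[C@@]2(C)C(=O)OC)[C@@H]1CC[Mg]I
F3 | step 5 | 1-tert-butyl 14-methyl (4E,8E)-5,9,13-trimethyl-12-oxo-13-(phenylselanyl)tetradeca-4,8-dienedioate | COC(=O)C(C)([Se]c1ccccc1)C(=O)CC/C(C)=C/CC/C(C)=C/CCC(=O)OC(C)(C)C
F4 | step 5 | racemic 6-methyl-6-(phenylselanyl) analogue of 10 (methylidene replaced by CH3 and SePh, ring stereocenters as in 10, mixture at C6) | CC1([Se]c2ccccc2)CC[C@H]2[C@@](C)(CCC(=O)[C@@]2(C)C(=O)OC)[C@@H]1CCC(=O)OC(C)(C)C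
F5 | step 6 | methyl (1S,4aS,5R,8aS)-5-[3-(tert-butoxy)-3-oxopropyl]-1,4a-dimethyl-6-methylidene-2-oxodecahydronaphthalene-1-carboxylate as the single enantiomer | C=C1CC[C@H]2[C@@](C)(CCC(=O)[C@@]2(C)C(=O)OC)[C@@H]1CCC(=O)OC(C)(C)C
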